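Remark: (E)-3-(3,4-dimethoxyphenyl)prop-2-en-1-ol and vinylmagnesium bromide solution are taken as purchasable; in the line notations, cyclopentadienyl ligands are drawn as sigma-bonded C5H5 rings.

## Structural features

Magnone B is a 2,3,4-trisubstituted oxolane (ring atoms O1, C2, C3, C4, C5; C5 is a plain CH2). C2 carries the 3,4,5-trimethoxyphenyl ring (ring A), C3 a hydroxymethyl group (carbon C6) and C4 a 3,4-dimethoxybenzoyl group (ketone carbon C7, bonded to ring B). The three stereocentres are contiguous, (2S,3R,4R): ring A is trans to C6, and C6 is cis to C7. C4 is alpha to the aryl ketone and its cis relation to C6 is the less stable arrangement, so base, enolisation or a late organometallic addition next to it can epimerise it; the benzylic ether C2–O1 is acid-labile and both arenes are electron-rich. The real difficulty is therefore the 3,4-cis pair at an epimerisable centre combined with 2,3-trans, not the connectivity. The feature that the key step exploits is that C7(=O)–C4–C3–C6–OH is a gamma-hydroxy ketone, the opened and oxidised form of a second oxolane ring (C7–O–C6) cis-fused to the first across C3–C4; in that bicyclic ether C4 is not enolisable and C7–H is a benzylic ether hydrogen activated by ring B. In addition, C3 bears the C6–O bond, so C3 can be released as a radical from a C3–C6 epoxide, with O1–C5 as the tether to a styrene-type C4=C7 acceptor and ring A on C2 as the only control element.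

## Logic of the disconnections

16 to 13. No skeletal bond is cut. In the backward sense the C7=O group and the free hydroxyl on C6 are rejoined as the ether C7(H)–O–C6; forward, the C7–H and C7–O(C6) bonds are cut by oxidation. The cut is made here because it removes the enolisable ketone, locks C3/C4 cis in a ring fusion and turns the target into an almost C2-symmetric bicycle. The demand on the forward step is that the oxidant takes the C7–H next to ring B and not the C2–H next to ring A, and leaves C4 alone.

13 to 8. The C3–C4 bond and the C7–O(C6) bond are cut, which opens both oxolane rings at once. The reason is polarity: C3 next to the C6–O bond is the natural radical from an oxirane, and C4=C7 conjugated to ring B is a natural radical acceptor. A bicycle with four stereocentres becomes an acyclic ether with one controlling stereocentre (C2) and an oxirane carbon whose configuration does not matter. The forward step must cyclise 5-exo faster than the radical is reduced, must set C3 and C4 from C2, and must capture C7 with the C6 oxygen.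

8 to 5 and 7. The O1–C5 bond is cut (ether synthesis). This divides the molecule into a ring A half and a ring B half of similar size. The forward alkylation must occur at the secondary oxygen of 5 without epoxide migration and by direct displacement at the allylic CH2 of 7.

5 to 4. The oxirane oxygen is removed, leaving the C3=C6 double bond. No stereocontrol is asked of the forward epoxidation, because the new centre is erased in the radical step.

4 to 3 to 1 and 2. The C2–C3 bond is cut (vinyl addition to the aldehyde), preceded in the forward sense by a resolution that fixes C2. The demand is high enantiopurity at C2, since every other stereocentre is derived from it.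

7 to 6. The C–Br bond is exchanged for C–OH; the forward step must keep the E double bond and deliver a bromide that is used at once.

## Other disconnections considered

Alternative 1: (the first that comes to mind) Cut the C7–ring B bond. Forward key step: addition of a ring-B aryllithium reagent to the cis-fused bicyclic lactone A1, which opens to the hydroxy ketone. A1 already holds the whole stereotriad, so this cut does not touch the real difficulty; A1 would itself need an aldol and lactonisation sequence with protecting groups that sets 2,3 and 3,4 in separate operations. The ketone would also be unmasked by a strongly basic organometallic beside the epimerisable C4, with risk of epimerisation and over-addition. The chosen plan unmasks it under neutral oxidative conditions and builds both rings in one step.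

Alternative 2: Cut C2–C3 and C4–C5. Forward key step: Lewis-acid (SnCl4) Prins–pinacol rearrangement (2-oxonia-Cope and aldol closure) of acetal A3, made from 1 and allylic diol A2, which would form the oxolane and the aryl ketone in one step. In the chair transition state ring A and the E-alkene substituent are both equatorial and the acyl group ends cis to ring A, so the expected product is A4, the C4 epimer of the protected target (3,4-trans). Reaching 16 would then need a contra-thermodynamic inversion at C4. The absolute sense would also rest on which substituent of the self-destroyed carbinol carbon prefers the equatorial site (ring B or the metal alkoxide; A2 and A3 are drawn for ring B equatorial), a small and uncertain bias.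

Alternative 3: Cut the C7–ring B bond on a symmetric framework. Forward key step: enantioselective desymmetrising acyl cross-coupling of the meso anhydride A5 with a ring-B arylzinc reagent (Pd(OAc)2 with a chiral bisphosphine), giving cis keto acid A6 with C3 and C4 set together. Ring A would then have to be introduced at C2, trans to the C3 substituent, by C–H arylation alpha to oxygen. C2–H and C5–H differ only by a remote substituent, and a carboxyl-directed arylation would deliver the cis isomer. The hardest relation is thus postponed to an unsolved late step on an epimerisable keto acid, whereas the chosen plan has ring A in place from the start and uses it as the control element.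

Key step: step 6

## Steps

Step 1
Reactants: 1 3,4,5-trimethoxybenzaldehyde; 2 vinylmagnesium bromide
Product: 3 rac-1-(3,4,5-trimethoxyphenyl)prop-2-en-1-ol
Conditions: THF, −78 to 0 °C; then aq. NH4Cl
Reagents that add atoms: none
Why: Grignard 1,2-addition of the vinyl nucleophile to a non-enolisable aldehyde forms the C2–C3 bond; the carbinol is racemic at this stage.

Step 2
Reactants: 3 rac-1-(3,4,5-trimethoxyphenyl)prop-2-en-1-ol
Product: 4 (S)-1-(3,4,5-trimethoxyphenyl)prop-2-en-1-ol
Conditions: Novozym 435 (immobilised Candida antarctica lipase B), vinyl acetate, MTBE, 30 °C, stopped at about 55% conversion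
Reagents that add atoms: none
Why: Lipase-catalysed kinetic resolution by enantiomer-selective transesterification: the enzyme should acylate the (R)-alcohol (aryl in the large pocket, vinyl in the medium pocket) and leave (S)-4, which fixes C2. No new stereocentre is formed; running past half conversion should give the recovered alcohol in high enantiopurity.

Step 3
Reactants: 4 (S)-1-(3,4,5-trimethoxyphenyl)prop-2-en-1-ol
Product: 5 (R)-[(2RS)-oxiran-2-yl](3,4,5-trimethoxyphenyl)methanol (both epimers at the oxirane carbon)
Conditions: mCPBA, CH2Cl2, 0 °C to rt
Reagents that add atoms: 3-chloroperoxybenzoic acid (mCPBA), OOC(=O)c1cccc(Cl)c1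
Why: Prilezhaev epoxidation of the terminal alkene, assisted by hydrogen bonding to the allylic hydroxyl. The configuration of the new oxirane carbon (C3) need not be controlled, because it becomes a planar radical in step 6; the carbinol centre is untouched and its descriptor changes from S to R only because the oxiranyl group outranks the aryl group.

Step 4
Reactants: 6 (E)-3-(3,4-dimethoxyphenyl)prop-2-en-1-ol
Product: 7 4-[(1E)-3-bromoprop-1-en-1-yl]-1,2-dimethoxybenzene
Conditions: PBr3, Et2O, 0 °C; used crude
Reagents that add atoms: phosphorus tribromide, BrP(Br)Br
Why: Conversion of a primary allylic alcohol into the bromide with PBr3 (displacement of the phosphite ester); the conjugated E double bond is retained and the labile bromide is used immediately.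

Step 5
Reactants: 5 (R)-[(2RS)-oxiran-2-yl](3,4,5-trimethoxyphenyl)methanol; 7 4-[(1E)-3-bromoprop-1-en-1-yl]-1,2-dimethoxybenzene
Product: 8 (2RS)-2-[(R)-{[(2E)-3-(3,4-dimethoxyphenyl)prop-2-en-1-yl]oxy}(3,4,5-trimethoxyphenyl)methyl]oxirane
Conditions: NaH, Bu4NI (cat.), THF, 0 °C to rt
Reagents that add atoms: none
Why: Williamson ether synthesis: the sodium alkoxide of 5 displaces the primary allylic bromide directly (attack at the conjugated terminus is disfavoured) and forms the O1–C5 bond. The aprotic medium and low temperature should keep epoxide migration slow; C2 is not touched.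

Step 6
Reactants: 8 (2RS)-2-[(R)-{[(2E)-3-(3,4-dimethoxyphenyl)prop-2-en-1-yl]oxy}(3,4,5-trimethoxyphenyl)methyl]oxirane
Product: 13 (+)-magnolin [(1S,3aR,4S,6aR)-1-(3,4-dimethoxyphenyl)-4-(3,4,5-trimethoxyphenyl)tetrahydro-1H,3H-furo[3,4-c]furan], via C3 radical 9 (not isolated), via benzylic radical 10 (not isolated), via benzyltitanium alkoxide 11 (not isolated), via benzylic iodide 12 (not isolated)
Conditions: Cp2TiCl2, Zn dust, THF, rt (slow addition of the resulting Cp2TiCl to 8 at high dilution); then I2, 60 °C
Reagents that add atoms: none
Why: Cp2TiCl (trivalent titanium) opens the oxirane by single-electron transfer at the C3–O bond (Nugent–RajanBabu reductive epoxide opening; closest known reaction type: titanocene-mediated radical cyclisation of epoxy alkenes) and gives the secondary radical 9, which is planar at C3, so both epimers of 8 converge on one intermediate. Radical 9 adds 5-exo-trig to C4 of the styrene-type double bond (new C3–C4 bond, first oxolane ring), a fast closure because the product radical 10 is benzylic. C3 and C4 are set in a chair-like transition state in which ring A on C2, the titanoxymethyl group on C3 and the alkene carbon C7 on C4 are all pseudo-equatorial, which corresponds to 2,3-trans and 3,4-cis; the only pre-existing stereocentre, C2, is the control element. A second Cp2TiCl traps 10 as benzyltitanium 11 (tetravalent titanium), iodine converts the C7–Ti bond into benzylic iodide 12, and the titanium alkoxide on C6 displaces iodide in a 5-exo-tet closure (SN1-like, through the cation stabilised by ring B) to form the second oxolane ring. This second closure can only give a cis-fused bicycle, so it also removes any 3,4-trans material from the product, and ring B should take the convex face at C7, a centre that step 7 erases. The step needs cyclisation to outrun reduction of 9 by Cp2TiCl (which would end in beta-elimination to an alkene) and 5-exo attack to beat 6-endo attack; the conjugated acceptor, the three-atom O1 tether and slow addition of the titanium reagent at high dilution should secure both.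

Step 7
Reactants: 13 (+)-magnolin [(1S,3aR,4S,6aR)-1-(3,4-dimethoxyphenyl)-4-(3,4,5-trimethoxyphenyl)tetrahydro-1H,3H-furo[3,4-c]furan]
Product: 16 magnone B [(3,4-dimethoxyphenyl)[(3R,4R,5S)-4-(hydroxymethyl)-5-(3,4,5-trimethoxyphenyl)oxolan-3-yl]methanone], via oxocarbenium ion 14 (not isolated), via cyclic hemiketal 15 (not isolated)
Conditions: DDQ, CH2Cl2/pH 7 phosphate buffer, 0 °C to rt
Reagents that add atoms: water, O
Why: DDQ oxidation of an electron-rich benzylic ether (the reaction type of oxidative 3,4-dimethoxybenzyl ether cleavage): hydride abstraction from C7–H gives oxocarbenium ion 14, water adds to give hemiketal 15, and ring opening releases the aryl ketone and the C6 hydroxyl. The C2–H next to ring A should be less reactive because the 4-methoxy group of ring A is twisted out of conjugation by its two neighbours. No stereocentre is formed; C4 should keep its configuration because the medium is buffered and because even a cis-fused enol ether formed from 14 can only reprotonate to the cis isomer.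

## Compound list

1 | 3,4,5-trimethoxybenzaldehyde | COc1cc(C=O)cc(OC)c1OC | starting material
2 | vinylmagnesium bromide | C=C[Mg]Br | starting material
3 | rac-1-(3,4,5-trimethoxyphenyl)prop-2-en-1-ol | C=CC(O)c1cc(OC)c(OC)c(OC)c1 | intermediate
4 | (S)-1-(3,4,5-trimethoxyphenyl)prop-2-en-1-ol | C=C[C@H](O)c1cc(OC)c(OC)c(OC)c1 | intermediate
5 | (R)-[(2RS)-oxiran-2-yl](3,4,5-trimethoxyphenyl)methanol, both epimers at the oxirane carbon | O[C@H](c1cc(OC)c(OC)c(OC)c1)C1CO1 | intermediate
6 | (E)-3-(3,4-dimethoxyphenyl)prop-2-en-1-ol | COc1ccc(/C=C/CO)cc1OC | starting material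
7 | 4-[(1E)-3-bromoprop-1-en-1-yl]-1,2-dimethoxybenzene | COc1ccc(/C=C/CBr)cc1OC | intermediate
8 | (2RS)-2-[(R)-{[(2E)-3-(3,4-dimethoxyphenyl)prop-2-en-1-yl]oxy}(3,4,5-trimethoxyphenyl)methyl]oxirane | COc1ccc(/C=C/CO[C@H](c2cc(OC)c(OC)c(OC)c2)C2CO2)cc1OC | intermediate
9 | C3 radical from ring opening of 8 (secondary radical at C3, Cp2ClTi–O on C6), not isolated | COc1ccc(/C=C/CO[C@H](c2cc(OC)c(OC)c(OC)c2)[CH]CO[Ti](Cl)(C2C=CC=C2)C2C=CC=C2)cc1OC | intermediate
10 | benzylic radical at C7 after 5-exo closure (oxolane formed, Cp2ClTi–O on C6), not isolated | COc1ccc([CH][C@H]2CO[C@H](c3cc(OC)c(OC)c(OC)c3)[C@H]2CO[Ti](Cl)(C2C=CC=C2)C2C=CC=C2)cc1OC | intermediate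
11 | benzyltitanium alkoxide (C7–TiCp2Cl and C6–O–TiCp2Cl), not isolated | COc1ccc(C([Ti](Cl)(C2C=CC=C2)C2C=CC=C2)[C@H]2CO[C@H](c3cc(OC)c(OC)c(OC)c3)[C@H]2CO[Ti](Cl)(C2C=CC=C2)C2C=CC=C2)cc1OC | intermediate
12 | benzylic iodide (C7–I, C6–O–TiCp2Cl), not isolated | COc1ccc(C(I)[C@H]2CO[C@H](c3cc(OC)c(OC)c(OC)c3)[C@H]2CO[Ti](Cl)(C2C=CC=C2)C2C=CC=C2)cc1OC | intermediate
13 | (+)-magnolin, (1S,3aR,4S,6aR)-1-(3,4-dimethoxyphenyl)-4-(3,4,5-trimethoxyphenyl)tetrahydro-1H,3H-furo[3,4-c]furan (a C7 epimer, if formed, is carried on) | COc1ccc([C@@H]4[C@H]2CO[C@H](c3cc(OC)c(OC)c(OC)c3)[C@H]2CO4)cc1OC | intermediate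
14 | bicyclic oxocarbenium ion at C7 (from hydride loss of 13), not isolated | COc1ccc(C4[C@H]2CO[C@H](c3cc(OC)c(OC)c(OC)c3)[C@H]2C[O+]=4)cc1OC | intermediate
15 | cyclic hemiketal (C7–OH in the bicycle), not isolated | COc1ccc(C4(O)[C@H]2CO[C@H](c3cc(OC)c(OC)c(OC)c3)[C@H]2CO4)cc1OC | intermediate
16 | magnone B, (3,4-dimethoxyphenyl)[(3R,4R,5S)-4-(hydroxymethyl)-5-(3,4,5-trimethoxyphenyl)oxolan-3-yl]methanone | COc1ccc(C(=O)[C@H]2CO[C@H](c3cc(OC)c(OC)c(OC)c3)[C@H]2CO)cc1OC | target

## Step count and risk

Total step count: 7. Longest linear sequence: 6 (steps 1, 2, 3, 5, 6, 7; step 4 is the one-step side branch).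

**Step 6 (key step).** The most likely failure is premature reduction of the C3 radical by a second Cp2TiCl, followed by beta-elimination of the titanium alkoxide (net deoxygenation) or hydrogen abstraction from the solvent. Incomplete 3,4-cis selectivity in the radical addition would lower the amount of material able to close the second ring. The fallback sets out from 4 and comes back at 13, and moves control of C4 from the radical step to a ring fusion. NaH and propargyl bromide give propargyl ether F1. Sonogashira coupling with 4-iodo-1,2-dimethoxybenzene (Pd(PPh3)2Cl2, CuI, Et3N) gives aryl alkyne F2. mCPBA epoxidises only the vinyl group to give epoxy alkyne F3. Cp2TiCl then triggers a 5-exo-dig cyclisation that sets only C3, and protic work-up gives benzylidene alcohol F4. Camphorsulfonic acid in CH2Cl2 protonates the electron-rich styrene at C4 and the C6 hydroxyl captures the benzylic cation, which can only close to the cis-fused bicycle 13.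

**Step 7.** The most likely failure is loss of site selectivity (hydride abstraction at C2–H next to ring A) or over-oxidation, for example dehydrogenation of a transient enol ether towards a furan. The fallback sets out from 4 and comes back at 16 without any C–H oxidation. The sequence described for step 6 is followed as far as benzylidene alcohol F4. Excess 9-BBN (the first equivalent caps the hydroxyl) then hydroborates the exocyclic alkene, with boron on the benzylic carbon and hydrogen delivered to C4 from the face away from the C6 substituent. Oxidation with NaBO3 gives diol F5, and MnO2 oxidises only the benzylic secondary alcohol to give 16.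

**Step 5.** The most likely failure is epoxide migration (Payne rearrangement) in the alkoxide of 5 before alkylation, which would place the ether on the primary oxygen; decomposition of the labile bromide is a second risk. The fallback sets out from 5 and 6 and comes back at 8, and avoids a free alkali alkoxide. 6 is converted with methyl chloroformate and pyridine into allyl methyl carbonate F6. The zinc alkoxide of 5 (Et2Zn, 0.5 equiv) is then allylated with F6 under Pd(PPh3)4 (zerovalent palladium) catalysis in THF, attack at the unhindered allyl terminus giving the linear ether.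

**Step 2.** The most likely failure is slow or poorly selective acylation, because the 3,5-dimethoxy substituents crowd the large pocket of the enzyme; this would give recovered alcohol of insufficient enantiopurity. The fallback sets out from 3 and comes back at 5, skipping 4, and replaces acyl transfer by enantiomer-selective epoxidation. Sharpless kinetic resolution (Ti(OiPr)4, D-(−)-diisopropyl tartrate, tert-butyl hydroperoxide 0.45 equiv, 4 Å molecular sieves, CH2Cl2, −20 °C) should epoxidise only the (S)-enantiomer and deliver 5 directly as one epimer, leaving the (R)-alcohol unreacted.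

## Further compounds

F1 | step 6 | 1,2,3-trimethoxy-5-[(1S)-1-(prop-2-yn-1-yloxy)prop-2-en-1-yl]benzene | C#CCO[C@H](c1cc(OC)c(OC)c(OC)c1)C=C
F2 | step 6 | 1,2-dimethoxy-4-(3-{[(1S)-1-(3,4,5-trimethoxyphenyl)prop-2-en-1-yl]oxy}prop-1-yn-1-yl)benzene | COc1ccc(C#CCO[C@H](c2cc(OC)c(OC)c(OC)c2)C=C)cc1OC
F3 | step 6 | (2RS)-2-[(R)-{[3-(3,4-dimethoxyphenyl)prop-2-yn-1-yl]oxy}(3,4,5-trimethoxyphenyl)methyl]oxirane | COc1ccc(C#CCO[C@H](c2cc(OC)c(OC)c(OC)c2)C2CO2)cc1OC
F4 | step 6 | [(2S,3R)-4-(3,4-dimethoxybenzylidene)-2-(3,4,5-trimethoxyphenyl)oxolan-3-yl]methanol (E/Z mixture) | COc1ccc(C=C2CO[C@H](c3cc(OC)c(OC)c(OC)c3)[C@H]2CO)cc1OC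
F5 | step 7 | (3,4-dimethoxyphenyl)[(3R,4R,5S)-4-(hydroxymethyl)-5-(3,4,5-trimethoxyphenyl)oxolan-3-yl]methanol (both carbinol epimers) | COc1ccc(C(O)[C@H]2CO[C@H](c3cc(OC)c(OC)c(OC)c3)[C@H]2CO)cc1OC
F6 | step 5 | (2E)-3-(3,4-dimethoxyphenyl)prop-2-en-1-yl methyl carbonate | COC(=O)OC/C=C/c1ccc(OC)c(OC)c1
F0 | step 2 | none | none
A1 | alternative 1 | (3aR,4S,6aR)-4-(3,4,5-trimethoxyphenyl)tetrahydro-1H,3H-furo[3,4-c]furan-1-one | O=C1[C@H]2CO[C@H](c3cc(OC)c(OC)c(OC)c3)[C@H]2CO1
A2 | alternative 2 | (2R,3E)-2-(3,4-dimethoxyphenyl)-5-[(triisopropylsilyl)oxy]pent-3-ene-1,2-diol | COc1ccc([C@](O)(/C=C/CO[Si](C(C)C)(C(C)C)C(C)C)CO)cc1OC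
A3 | alternative 2 | (4R)-4-(3,4-dimethoxyphenyl)-4-[(1E)-3-[(triisopropylsilyl)oxy]prop-1-en-1-yl]-2-(3,4,5-trimethoxyphenyl)-1,3-dioxolane (either configuration at the acetal carbon) | COc1ccc([C@]2(/C=C/CO[Si](C(C)C)(C(C)C)C(C)C)COC(c3cc(OC)c(OC)c(OC)c3)O2)cc1OC
A4 | alternative 2 | (3,4-dimethoxyphenyl)[(3S,4R,5S)-4-{[(triisopropylsilyl)oxy]methyl}-5-(3,4,5-trimethoxyphenyl)oxolan-3-yl]methanone | COc1ccc(C(=O)[C@@H]2CO[C@H](c3cc(OC)c(OC)c(OC)c3)[C@H]2CO[Si](C(C)C)(C(C)C)C(C)C)cc1OC
A5 | alternative 3 | (3aR,6aS)-tetrahydro-1H,3H-furo[3,4-c]furan-1,3-dione (meso, cis-fused) | O=C1OC(=O)[C@H]2COC[C@@H]12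
A6 | alternative 3 | (3S,4R)-4-(3,4-dimethoxybenzoyl)oxolane-3-carboxylic acid | COc1ccc(C(=O)[C@H]2COC[C@H]2C(O)=O)cc1OC
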